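The route rests on the C7–C16 bond of the cyclopentane (C4–C5–C6–C7–C16; trinervitane numbering). The target has an exocyclic methylene C15=C17 next to C16 and an oxygen at C9, two carbons from C7: the retron of an allylsilane–enone addition. The precursor is therefore a bicyclic 7,16-seco compound: ring A cyclohexene carrying a C15 CH2SiMe3 group, bridged by a 14-membered ring with a (7E)-C7=C8–C9=O enone and the (11E)-olefin. One transannular Hosomi–Sakurai reaction closes the cyclopentane, turns the 14-membered ring into the eleven-membered ring, creates C15=C17 and sets C16, C7 and C8. A temporary lactone between O3 and C13 controls C1 and C4 earlier.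

Key step: step 17

Remark: atom numbers in names and explanations follow the trinervitane skeleton of the target (ring A = C1, C2, C3, C4, C16, C15; cyclopentane = C4, C5, C6, C7, C16; eleven-membered ring = C1, C15, C16, C7 to C14; C17 = methylene carbon on C15; C18, C19, C20 = methyls on C4, C8, C12). Compounds 1 and 12 are taken as commercial.

Step 1
Reactants: 1 1,4-dioxaspiro[4.5]dec-6-en-8-one
Product: 2 7-iodo-1,4-dioxaspiro[4.5]dec-6-en-8-one
Conditions: I2, pyridine, CH2Cl2, 0 to 23 °C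
Reagents that add atoms: iodine, II
Why: α-iodination of the enone by reversible β-addition of pyridine, iodination of the enolate and elimination is standard for cyclic enones and should leave the ketal untouched.

Step 2
Reactants: 2 7-iodo-1,4-dioxaspiro[4.5]dec-6-en-8-one
Product: 3 7-methyl-1,4-dioxaspiro[4.5]dec-6-en-8-one
Conditions: Me4Sn, Pd2(dba)3 (cat.), AsPh3, CuI (cat.), NMP, 80 °C
Reagents that add atoms: tetramethylstannane, C[Sn](C)(C)C
Why: Stille coupling of the α-iodoenone should replace iodine by the future C18 methyl group.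

Step 3
Reactants: 3 7-methyl-1,4-dioxaspiro[4.5]dec-6-en-8-one
Product: 5 (4S)-4-hydroxy-3-methylcyclohex-2-en-1-one, via ketal alcohol 4 (not isolated)
Conditions: (R)-2-methyl-CBS-oxazaborolidine [(R)-tetrahydro-1-methyl-3,3-diphenyl-1H,3H-pyrrolo[1,2-c][1,3,2]oxazaborole] (0.2 equiv), BH3·SMe2, THF, −20 °C; then 1 M HCl, THF, 23 °C
Reagents that add atoms: water, O
Why: Corey–Bakshi–Shibata reduction with the α-methylvinyl side as the large group should give the (S)-carbinol (future C3), and aqueous acid then hydrolyses the ketal to the conjugated enone.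

Step 4
Reactants: 5 (4S)-4-hydroxy-3-methylcyclohex-2-en-1-one
Product: 7 (1S,5S)-8-methyl-2-oxabicyclo[3.3.1]non-7-ene-3,6-dione, via hydroxy ester 6 (not isolated)
Conditions: LiN(i-Pr)2 (2.1 equiv), THF, −78 °C; BrCH2CO2Me, −78 to 23 °C
Reagents that add atoms: methyl bromoacetate, COC(=O)CBr
Why: The dianion (alkoxide plus kinetic α′-enolate) is C-alkylated and only the epimer with the acetate arm cis to O3 can close the bridged δ-lactone, while the other epimerises at C1 (α to the ketone) through the lithium methoxide released, so the temporary lactone sets C1 relative to C3.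

Step 5
Reactants: 7 (1S,5S)-8-methyl-2-oxabicyclo[3.3.1]non-7-ene-3,6-dione
Product: 9 (1S,5S,8S)-8-(but-3-en-1-yl)-8-methyl-3-oxo-2-oxabicyclo[3.3.1]non-6-en-6-yl trifluoromethanesulfonate, via silyl enol ether 8 (not isolated)
Conditions: CH2=CHCH2CH2MgBr, CuBr·SMe2 (0.1 equiv), Me3SiCl, HMPA, THF, −78 °C; then PhNTf2, CsF, DME, 23 °C
Reagents that add atoms: but-3-enylmagnesium bromide, C=CCC[Mg]Br; N-phenyl-bis(trifluoromethanesulfonimide), O=S(=O)(N(c1ccccc1)S(=O)(=O)C(F)(F)F)C(F)(F)F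
Why: Copper-catalysed, silyl-chloride-accelerated conjugate addition should build the C4 quaternary centre on the face anti to the lactone bridge (butenyl trans to O3 and to the C1 arm), and fluoride-mediated triflation of the regiodefined enol ether fixes the C15=C16 double bond.

Step 6
Reactants: 9 (1S,5S,8S)-8-(but-3-en-1-yl)-8-methyl-3-oxo-2-oxabicyclo[3.3.1]non-6-en-6-yl trifluoromethanesulfonate
Product: 10 (1S,5S,8S)-8-(but-3-en-1-yl)-8-methyl-6-[(trimethylsilyl)methyl]-2-oxabicyclo[3.3.1]non-6-en-3-one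
Conditions: Me3SiCH2MgCl, Fe(acac)3 (0.05 equiv), THF/NMP, −30 °C
Reagents that add atoms: (trimethylsilyl)methylmagnesium chloride, C[Si](C)(C)C[Mg]Cl
Why: Iron-catalysed Kumada-type coupling of the enol triflate is fast at low temperature and should spare the lactone, giving the allylsilane with C17 in place.

Step 7
Reactants: 10 (1S,5S,8S)-8-(but-3-en-1-yl)-8-methyl-6-[(trimethylsilyl)methyl]-2-oxabicyclo[3.3.1]non-6-en-3-one
Product: 11 (1S,5S,8S)-8-(but-3-en-1-yl)-8-methyl-6-[(trimethylsilyl)methyl]-2-oxabicyclo[3.3.1]non-6-en-3-ol (lactol)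
Conditions: i-Bu2AlH (1.1 equiv), CH2Cl2, −78 °C
Reagents that add atoms: none
Why: Hydride reduction of the lactone stops at the aluminium acetal at −78 °C and should unmask C13 at the aldehyde oxidation level.

Step 8
Reactants: 12 pent-3-yn-1-ol
Product: 14 (3E)-4-iodopent-3-en-1-ol, via alkenylzirconocene 13 (not isolated)
Conditions: Cp2Zr(H)Cl (2.2 equiv), THF, 23 °C; then I2, 0 °C
Reagents that add atoms: iodine, II
Why: syn-Hydrozirconation should place zirconium on the methyl-bearing alkyne carbon distal to the oxygen, and iodinolysis with retention gives the (E)-vinyl iodide (future C11=C12 geometry).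

Step 9
Reactants: 14 (3E)-4-iodopent-3-en-1-ol
Product: 16 (3E)-4-iodopent-3-enoic acid, via aldehyde 15 (not isolated)
Conditions: TEMPO (0.1 equiv), PhI(OAc)2 (2.2 equiv), MeCN/H2O, 23 °C
Reagents that add atoms: water, O
Why: Oxoammonium oxidation in aqueous acetonitrile should take the primary alcohol through the aldehyde hydrate to the acid without touching the vinyl iodide.

Step 10
Reactants: 16 (3E)-4-iodopent-3-enoic acid
Product: 18 (3E)-4-iodo-N-methoxy-N-methylpent-3-enamide, via acyl imidazole 17 (not isolated)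
Conditions: 1,1'-carbonyldiimidazole, CH2Cl2, 23 °C; then MeNH(OMe)·HCl
Reagents that add atoms: N,O-dimethylhydroxylamine hydrochloride, CNOC.Cl
Why: Aminolysis of the acyl imidazole gives the Weinreb amide, a masked C9 acyl group that should survive the organochromium, oxidation, reduction and silylation steps that follow.

Step 11
Reactants: 11 lactol; 18 (3E)-4-iodo-N-methoxy-N-methylpent-3-enamide
Product: 19 (3E)-6-[(1R,4S,5S)-4-(but-3-en-1-yl)-5-hydroxy-4-methyl-2-[(trimethylsilyl)methyl]cyclohex-2-en-1-yl]-5-hydroxy-N-methoxy-N,4-dimethylhex-3-enamide (both C13 epimers)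
Conditions: CrCl2 (4 equiv), NiCl2 (0.02 equiv), DMSO, 23 °C
Reagents that add atoms: none
Why: In this Nozaki–Hiyama–Kishi coupling the alkenylchromium species (olefin geometry retained) adds only to the aldehyde form of the lactol and should tolerate the amide and the allylsilane; the C13 configuration is not controlled here and is set in steps 12 and 13.

Step 12
Reactants: 19 diol (C13 epimers)
Product: 20 (3E)-6-[(1S,4S,5S)-4-(but-3-en-1-yl)-5-hydroxy-4-methyl-2-[(trimethylsilyl)methyl]cyclohex-2-en-1-yl]-N-methoxy-N,4-dimethyl-5-oxohex-3-enamide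
Conditions: MnO2, CH2Cl2, 23 °C
Reagents that add atoms: none
Why: MnO2 should oxidise only the allylic C13 alcohol and leave the saturated C3 alcohol.

Step 13
Reactants: 20 hydroxy enone
Product: 21 (3E,5R)-6-[(1R,4S,5S)-4-(but-3-en-1-yl)-5-hydroxy-4-methyl-2-[(trimethylsilyl)methyl]cyclohex-2-en-1-yl]-5-hydroxy-N-methoxy-N,4-dimethylhex-3-enamide
Conditions: (S)-2-methyl-CBS-oxazaborolidine (1 equiv), catecholborane, toluene, −78 °C
Reagents that add atoms: none
Why: Corey–Bakshi–Shibata reduction under reagent control, with the α-methylalkenyl group as the large substituent, should give the (13R)-allylic alcohol, and catecholborane leaves the amide and the olefins alone.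

Step 14
Reactants: 21 (13R)-diol
Product: 22 (3E,5R)-5-(tert-butyldimethylsilyloxy)-6-[(1R,4S,5S)-4-(but-3-en-1-yl)-5-(tert-butyldimethylsilyloxy)-4-methyl-2-[(trimethylsilyl)methyl]cyclohex-2-en-1-yl]-N-methoxy-N,4-dimethylhex-3-enamide
Conditions: t-BuMe2SiOTf, 2,6-lutidine, CH2Cl2, −78 to 0 °C
Reagents that add atoms: tert-butyldimethylsilyl trifluoromethanesulfonate, CC(C)(C)[Si](C)(C)OS(=O)(=O)C(F)(F)F
Why: The silyl triflate should protect both secondary alcohols (O3 and O13), with the base buffering against protodesilylation of the allylsilane.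

Step 15
Reactants: 22 bis-silyl ether Weinreb amide
Product: 23 (5E,7R)-7-(tert-butyldimethylsilyloxy)-8-[(1R,4S,5S)-4-(but-3-en-1-yl)-5-(tert-butyldimethylsilyloxy)-4-methyl-2-[(trimethylsilyl)methyl]cyclohex-2-en-1-yl]-2,6-dimethylocta-1,5-dien-3-one
Conditions: CH2=C(CH3)MgBr, THF, −20 to 0 °C; aq. NH4Cl
Reagents that add atoms: isopropenylmagnesium bromide, CC(=C)[Mg]Br
Why: Grignard addition to the Weinreb amide stops at the chelated tetrahedral intermediate and should give the isopropenyl ketone (C8, C9, C19) on work-up.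

Step 16
Reactants: 23 isopropenyl ketone
Product: 24 (1R,3S,4S,7E,11E,13R)-3,13-bis(tert-butyldimethylsilyloxy)-17-(trimethylsilyl)-7,16-secotrinervita-7,11,15-trien-9-one
Conditions: second-generation Hoveyda–Grubbs catalyst (0.1 equiv), toluene (1 mM), 80 °C
Reagents that add atoms: none
Why: Ring-closing metathesis between the monosubstituted butenyl olefin and the 1,1-disubstituted enone olefin should close the 14-membered ring as the conjugated (7E)-enone, the trisubstituted olefins being inert.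

Step 17
Reactants: 24 bicyclic allylsilane enone
Product: 26 (1R,3S,4S,7R,8S,11E,13R,16S)-3,13-bis(tert-butyldimethylsilyloxy)trinervita-11,15(17)-dien-9-one, via aluminium enolate 25 (not isolated)
Conditions: EtAlCl2 (1.5 equiv), CH2Cl2, −78 to −20 °C; aq. NaHCO3; then DBU (0.2 equiv), CH2Cl2, 0 °C
Reagents that add atoms: none
Why: EtAlCl2 activates the C9 ketone, the allylsilane γ-carbon C16 adds to C7 across the 14-membered ring, and the β-silyl cation at C15 collapses with loss of Me3SiCl to give C15=C17 and enolate 25; the closest known type is the Lewis-acid-promoted intramolecular Hosomi–Sakurai 1,4-addition, run here transannularly. The cyclopentane closes in a 5-exo-trig mode (C7=C8 exocyclic to the new ring), and the same bond divides the 14-membered ring into the cyclopentane and the eleven-membered ring, so no further ring closure is needed. C16: the three-atom tether C4–C5–C6 delivers C7 to the face of C16 syn to C5, which enforces the cis ring fusion (H16 cis to C18) with anti departure of silicon. C7: C8 should end cis to C15 on the new ring, because the bridge C8 to C14 with its (11E)-olefin has to span C15 and C8 and the trans arrangement would force C17 into the eleven-membered ring. C8: set on protonation of 25 and equilibrated with DBU to the epimer expected to be more stable, with H8 turned to the concave face over ring A and C19 outward. The step needs 1,4- over 1,2-addition (five- against seven-membered ring) and C–C bond formation faster than protodesilylation, which the proximity of C16 and C7 in the bridged macrocycle and aprotic low-temperature conditions should secure.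

Step 18
Reactants: 26 tricyclic ketone
Product: 27 (1R,3S,4S,7R,8S,9S,11E,13R,16S)-3,13-bis(tert-butyldimethylsilyloxy)trinervita-11,15(17)-dien-9-ol
Conditions: (R)-2-methyl-CBS-oxazaborolidine (1 equiv), catecholborane, toluene, −40 °C
Reagents that add atoms: none
Why: Corey–Bakshi–Shibata reduction with the α-branched C8 side as the large group should give the (9S)-alcohol under reagent control, and catecholborane avoids hydroboration of the C15=C17 olefin.

Step 19
Reactants: 27 bis-silyl ether alcohol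
Product: 28 (1R,3S,4S,7R,8S,9S,11E,13R,16S)-trinervita-11,15(17)-diene-3,9,13-triol
Conditions: Bu4NF, THF, 50 °C
Reagents that add atoms: none
Why: Fluoride should cleave both silyl ethers, the hindered O3 ether requiring gentle heating.

Step 20
Reactants: 28 triol
Product: 29 (1S,3S,4S,7R,8S,9S,11S,12S,13R,16S)-11,12-epoxytrinervit-15(17)-ene-3,9,13-triol
Conditions: mCPBA (1.05 equiv), NaHCO3, CH2Cl2, −20 to 0 °C
Reagents that add atoms: 3-chloroperoxybenzoic acid, OOC(=O)c1cccc(Cl)c1
Why: The trisubstituted C11=C12 olefin is more nucleophilic than the shielded C15=C17, and hydrogen-bond delivery from the C13 hydroxyl (H13 eclipsing the olefin to minimise allylic 1,3-strain) to the outer face of the (E)-olefin should give the threo epoxy alcohol of the target.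

Step 21
Reactants: 29 epoxy triol
Product: 30 (1S,3S,4S,7R,8S,9S,11S,12R,13R,16S)-11,12-epoxytrinervit-15(17)-ene-3,9,13-triyl tripropanoate (CNP0332420.1)
Conditions: (EtCO)2O, DMAP, Et3N, CH2Cl2, 23 °C
Reagents that add atoms: propanoic anhydride, CCC(=O)OC(=O)CC
Why: DMAP-catalysed acylation of the three secondary hydroxyls should give the tripropanoate without opening the epoxide.

Compound list

1 | 1,4-dioxaspiro[4.5]dec-6-en-8-one | O=C1CCC2(OCCO2)C=C1 | starting material
2 | 7-iodo-1,4-dioxaspiro[4.5]dec-6-en-8-one | O=C1CCC2(OCCO2)C=C1I | intermediate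
3 | 7-methyl-1,4-dioxaspiro[4.5]dec-6-en-8-one | O=C1CCC2(OCCO2)C=C1C | intermediate
4 | (8S)-7-methyl-1,4-dioxaspiro[4.5]dec-6-en-8-ol | O[C@H]1CCC2(OCCO2)C=C1C | intermediate (not isolated)
5 | (4S)-4-hydroxy-3-methylcyclohex-2-en-1-one | O[C@H]1CCC(=O)C=C1C | intermediate
6 | methyl 2-[(5S)-5-hydroxy-4-methyl-2-oxocyclohex-3-en-1-yl]acetate (both C1 epimers) | COC(=O)CC1C[C@H](O)C(C)=CC1=O | intermediate (not isolated)
7 | (1S,5S)-8-methyl-2-oxabicyclo[3.3.1]non-7-ene-3,6-dione (O3–C13 lactone bridging C1 and C3 of ring A) | O=C1C[C@@H]2C[C@H](O1)C(C)=CC2=O | intermediate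
8 | (1S,5S,8S)-8-(but-3-en-1-yl)-8-methyl-6-(trimethylsilyloxy)-2-oxabicyclo[3.3.1]non-6-en-3-one | O=C1C[C@@H]2C[C@H](O1)[C@@](C)(CCC=C)C=C2O[Si](C)(C)C | intermediate (not isolated)
9 | (1S,5S,8S)-8-(but-3-en-1-yl)-8-methyl-3-oxo-2-oxabicyclo[3.3.1]non-6-en-6-yl trifluoromethanesulfonate | O=C1C[C@@H]2C[C@H](O1)[C@@](C)(CCC=C)C=C2OS(=O)(=O)C(F)(F)F | intermediate
10 | (1S,5S,8S)-8-(but-3-en-1-yl)-8-methyl-6-[(trimethylsilyl)methyl]-2-oxabicyclo[3.3.1]non-6-en-3-one | O=C1C[C@@H]2C[C@H](O1)[C@@](C)(CCC=C)C=C2C[Si](C)(C)C | intermediate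
11 | (1S,5S,8S)-8-(but-3-en-1-yl)-8-methyl-6-[(trimethylsilyl)methyl]-2-oxabicyclo[3.3.1]non-6-en-3-ol (lactol, both anomers) | OC1C[C@@H]2C[C@H](O1)[C@@](C)(CCC=C)C=C2C[Si](C)(C)C | intermediate
12 | pent-3-yn-1-ol | CC#CCCO | starting material
13 | (E)-alkenylzirconocene chloride from 12, oxygen also zirconated | C/C(=C\CCO[Zr](Cl)(C1C=CC=C1)C1C=CC=C1)[Zr](Cl)(C1C=CC=C1)C1C=CC=C1 | intermediate (not isolated)
14 | (3E)-4-iodopent-3-en-1-ol | C/C(I)=C\CCO | intermediate
15 | (3E)-4-iodopent-3-enal | C/C(I)=C\CC=O | intermediate (not isolated)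
16 | (3E)-4-iodopent-3-enoic acid | C/C(I)=C\CC(=O)O | intermediate
17 | (3E)-1-(imidazol-1-yl)-4-iodopent-3-en-1-one | C/C(I)=C\CC(=O)n1ccnc1 | intermediate (not isolated)
18 | (3E)-4-iodo-N-methoxy-N-methylpent-3-enamide | C/C(I)=C\CC(=O)N(C)OC | intermediate
19 | (3E)-6-[(1R,4S,5S)-4-(but-3-en-1-yl)-5-hydroxy-4-methyl-2-[(trimethylsilyl)methyl]cyclohex-2-en-1-yl]-5-hydroxy-N-methoxy-N,4-dimethylhex-3-enamide (both C13 epimers) | O[C@H]1C[C@@H](CC(O)/C(C)=C/CC(=O)N(C)OC)C(C[Si](C)(C)C)=C[C@]1(C)CCC=C | intermediate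
20 | (3E)-6-[(1S,4S,5S)-4-(but-3-en-1-yl)-5-hydroxy-4-methyl-2-[(trimethylsilyl)methyl]cyclohex-2-en-1-yl]-N-methoxy-N,4-dimethyl-5-oxohex-3-enamide | O[C@H]1C[C@@H](CC(=O)/C(C)=C/CC(=O)N(C)OC)C(C[Si](C)(C)C)=C[C@]1(C)CCC=C | intermediate
21 | (3E,5R)-6-[(1R,4S,5S)-4-(but-3-en-1-yl)-5-hydroxy-4-methyl-2-[(trimethylsilyl)methyl]cyclohex-2-en-1-yl]-5-hydroxy-N-methoxy-N,4-dimethylhex-3-enamide | O[C@H]1C[C@@H](C[C@@H](O)/C(C)=C/CC(=O)N(C)OC)C(C[Si](C)(C)C)=C[C@]1(C)CCC=C | intermediate
22 | (3E,5R)-5-(tert-butyldimethylsilyloxy)-6-[(1R,4S,5S)-4-(but-3-en-1-yl)-5-(tert-butyldimethylsilyloxy)-4-methyl-2-[(trimethylsilyl)methyl]cyclohex-2-en-1-yl]-N-methoxy-N,4-dimethylhex-3-enamide | CC(C)(C)[Si](C)(C)O[C@H]1C[C@@H](C[C@@H](O[Si](C)(C)C(C)(C)C)/C(C)=C/CC(=O)N(C)OC)C(C[Si](C)(C)C)=C[C@]1(C)CCC=C | intermediate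
23 | (5E,7R)-7-(tert-butyldimethylsilyloxy)-8-[(1R,4S,5S)-4-(but-3-en-1-yl)-5-(tert-butyldimethylsilyloxy)-4-methyl-2-[(trimethylsilyl)methyl]cyclohex-2-en-1-yl]-2,6-dimethylocta-1,5-dien-3-one | CC(C)(C)[Si](C)(C)O[C@H]1C[C@@H](C[C@@H](O[Si](C)(C)C(C)(C)C)/C(C)=C/CC(=O)C(C)=C)C(C[Si](C)(C)C)=C[C@]1(C)CCC=C | intermediate
24 | (1R,3S,4S,7E,11E,13R)-3,13-bis(tert-butyldimethylsilyloxy)-17-(trimethylsilyl)-7,16-secotrinervita-7,11,15-trien-9-one (ring A bridged by the 14-membered ring) | CC(C)(C)[Si](C)(C)O[C@H]1C[C@H]2C[C@@H](O[Si](C)(C)C(C)(C)C)/C(C)=C/CC(=O)/C(C)=C/CC[C@@]1(C)C=C2C[Si](C)(C)C | intermediate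
25 | C9 chloro(ethyl)aluminium enolate of 26 (C8=C9) | C=C1[C@H]2C[C@H](O[Si](C)(C)C(C)(C)C)[C@@]3(C)CC[C@@H](C(C)=C(O[Al](Cl)CC)C/C=C(C)/[C@H](O[Si](C)(C)C(C)(C)C)C2)[C@@H]13 | intermediate (not isolated)
26 | (1R,3S,4S,7R,8S,11E,13R,16S)-3,13-bis(tert-butyldimethylsilyloxy)trinervita-11,15(17)-dien-9-one | C=C1[C@H]2C[C@H](O[Si](C)(C)C(C)(C)C)[C@@]3(C)CC[C@@H]([C@H](C)C(=O)C/C=C(C)/[C@H](O[Si](C)(C)C(C)(C)C)C2)[C@@H]13 | intermediate
27 | (1R,3S,4S,7R,8S,9S,11E,13R,16S)-3,13-bis(tert-butyldimethylsilyloxy)trinervita-11,15(17)-dien-9-ol | C=C1[C@H]2C[C@H](O[Si](C)(C)C(C)(C)C)[C@@]3(C)CC[C@@H]([C@H](C)[C@@H](O)C/C=C(C)/[C@H](O[Si](C)(C)C(C)(C)C)C2)[C@@H]13 | intermediate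
28 | (1R,3S,4S,7R,8S,9S,11E,13R,16S)-trinervita-11,15(17)-diene-3,9,13-triol | C=C1[C@H]2C[C@H](O)[C@@]3(C)CC[C@@H]([C@H](C)[C@@H](O)C/C=C(C)/[C@H](O)C2)[C@@H]13 | intermediate
29 | (1S,3S,4S,7R,8S,9S,11S,12S,13R,16S)-11,12-epoxytrinervit-15(17)-ene-3,9,13-triol | C=C1[C@H]2C[C@H](O)[C@@]3(C)CC[C@@H]([C@H](C)[C@@H](O)C[C@@H]4O[C@@]4(C)[C@H](O)C2)[C@@H]13 | intermediate
30 | (1S,3S,4S,7R,8S,9S,11S,12R,13R,16S)-11,12-epoxytrinervit-15(17)-ene-3,9,13-triyl tripropanoate | C=C1[C@H]2C[C@H](OC(=O)CC)[C@@]3(C)CC[C@@H]([C@H](C)[C@@H](OC(=O)CC)C[C@@H]4O[C@@]4(C)[C@H](OC(=O)CC)C2)[C@@H]13 | target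

Total step count: 21 (ring line steps 1 to 7, side-chain line steps 8 to 10, joined line steps 11 to 21).
Longest linear sequence: 18 steps (1 to 7, then 11 to 21).

Steps most likely to fail

Step 17. The allylsilane may be protodesilylated before it reacts, or C16 may not reach C7 in the bridged macrocycle, so that no transannular bond or the 1,2-adduct forms. The fallback makes the same C16–C7 bond by a transannular Lewis-acid-promoted ene reaction. It sets out from 9: iron-catalysed coupling with MeMgBr should give the 15-methyl lactone F1, and i-Bu2AlH its lactol F2. Coupling with 18 under the conditions of step 11 gives the diol F3, MnO2 the enone F4, (S)-CBS reduction the (13R)-diol F5, silylation the bis-silyl ether F6, isopropenylmagnesium bromide the isopropenyl ketone F7, and ring-closing metathesis the 15-methyl macrocycle F8. Me2AlCl (CH2Cl2, −78 to 0 °C) should then join C16 to C7 while a C17 hydrogen passes suprafacially to C8; syn addition across the (7E)-olefin corresponds to (7R,8S), and the exocyclic methylene forms if hydrogen is taken from C17 and not from C1. The route is rejoined at 26.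

Step 16. Intermolecular metathesis (oligomerisation) may outrun ring closure onto the electron-poor 1,1-disubstituted olefin. The fallback sets out from 22: i-Bu2AlH reduces the Weinreb amide to the aldehyde F9, and isopropenylmagnesium bromide gives the allylic alcohol F10 (C9 epimers). Ring-closing metathesis is then run on this electron-rich, hydroxyl-bearing olefin to give the macrocyclic allylic alcohol F11, and Dess–Martin periodinane oxidises it to the enone. The route is rejoined at 24.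

Step 18. Substrate (Felkin–Anh) control may override the catalyst, so that hydride adds to the other face of C9. The fallback sets out from 26 and uses that bias on purpose: Li(s-Bu)3BH (THF, −78 °C) should give the 9-epimeric alcohol F12. Mitsunobu inversion (PPh3, diisopropyl azodicarboxylate, 4-nitrobenzoic acid) gives the (9S)-4-nitrobenzoate F13, and K2CO3 in MeOH cleaves the ester. The route is rejoined at 27.

Further compounds

F1 | step 17 | (1S,5S,8S)-8-(but-3-en-1-yl)-6,8-dimethyl-2-oxabicyclo[3.3.1]non-6-en-3-one | O=C1C[C@@H]2C[C@H](O1)[C@@](C)(CCC=C)C=C2C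
F2 | step 17 | (1S,5S,8S)-8-(but-3-en-1-yl)-6,8-dimethyl-2-oxabicyclo[3.3.1]non-6-en-3-ol (lactol) | OC1C[C@@H]2C[C@H](O1)[C@@](C)(CCC=C)C=C2C
F3 | step 17 | 15-methyl analogue of 19 (CH3 in place of CH2SiMe3, both C13 epimers) | O[C@H]1C[C@@H](CC(O)/C(C)=C/CC(=O)N(C)OC)C(C)=C[C@]1(C)CCC=C
F4 | step 17 | 15-methyl analogue of 20 | O[C@H]1C[C@@H](CC(=O)/C(C)=C/CC(=O)N(C)OC)C(C)=C[C@]1(C)CCC=C
F5 | step 17 | 15-methyl analogue of 21 | O[C@H]1C[C@@H](C[C@@H](O)/C(C)=C/CC(=O)N(C)OC)C(C)=C[C@]1(C)CCC=C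
F6 | step 17 | 15-methyl analogue of 22 | CC(C)(C)[Si](C)(C)O[C@H]1C[C@@H](C[C@@H](O[Si](C)(C)C(C)(C)C)/C(C)=C/CC(=O)N(C)OC)C(C)=C[C@]1(C)CCC=C
F7 | step 17 | 15-methyl analogue of 23 | CC(C)(C)[Si](C)(C)O[C@H]1C[C@@H](C[C@@H](O[Si](C)(C)C(C)(C)C)/C(C)=C/CC(=O)C(C)=C)C(C)=C[C@]1(C)CCC=C
F8 | step 17 | (7E,11E)-3,13-bis(tert-butyldimethylsilyloxy)-7,16-secotrinervita-7,11,15-trien-9-one (15-methyl analogue of 24) | CC(C)(C)[Si](C)(C)O[C@H]1C[C@H]2C[C@@H](O[Si](C)(C)C(C)(C)C)/C(C)=C/CC(=O)/C(C)=C/CC[C@@]1(C)C=C2C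
F9 | step 16 | C9 aldehyde from 22 | CC(C)(C)[Si](C)(C)O[C@H]1C[C@@H](C[C@@H](O[Si](C)(C)C(C)(C)C)/C(C)=C/CC=O)C(C[Si](C)(C)C)=C[C@]1(C)CCC=C
F10 | step 16 | C9 isopropenyl carbinol (C9 epimers) | CC(C)(C)[Si](C)(C)O[C@H]1C[C@@H](C[C@@H](O[Si](C)(C)C(C)(C)C)/C(C)=C/CC(O)C(C)=C)C(C[Si](C)(C)C)=C[C@]1(C)CCC=C
F11 | step 16 | macrocyclic C9 allylic alcohol (9-hydroxy analogue of 24) | CC(C)(C)[Si](C)(C)O[C@H]1C[C@H]2C[C@@H](O[Si](C)(C)C(C)(C)C)/C(C)=C/CC(O)/C(C)=C/CC[C@@]1(C)C=C2C[Si](C)(C)C
F12 | step 18 | (9R)-epimer of 27 | C=C1[C@H]2C[C@H](O[Si](C)(C)C(C)(C)C)[C@@]3(C)CC[C@@H]([C@H](C)[C@H](O)C/C=C(C)/[C@H](O[Si](C)(C)C(C)(C)C)C2)[C@@H]13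
F13 | step 18 | (9S)-4-nitrobenzoate of 27 | C=C1[C@H]2C[C@H](O[Si](C)(C)C(C)(C)C)[C@@]3(C)CC[C@@H]([C@H](C)[C@@H](OC(=O)c4ccc(cc4)[N+](=O)[O-])C/C=C(C)/[C@H](O[Si](C)(C)C(C)(C)C)C2)[C@@H]13
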